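Amounts here were counted in substrate units, so a percent of target and a percent of isomer of the product could be added straight up, and the question was how much of that sum was still target.

| flask | substrate | temperature | remark | time |
|---|---|---|---|---|
| south-west | 1 M | 25 °C | run made earlier |  |
| south-east | 1.5 M | 45 °C | run made earlier |  |
| theta | 2.0 M | 45 °C |  | 3.0 h |
| alpha | 2.0 M | 60 °C |  | 3.0 h |
| gamma | 2.0 M | 30 °C |  | 3.0 h |

south-west run (percent of the substrate charged)

| time / h | target / % | isomer of the product / % | substrate / % |
|---|---|---|---|
| 0.333 | 18.7 | 0 | 82.2 |
| 0.833 | 37.0 | 0.7 | 61.9 |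
| 2.00 | 56.1 | 1.1 | 41.8 |
| 2.50 | 63.2 | 1.6 | 36.4 |
| 4.00 | 71.1 | 1.9 | 26.6 |
| 5.00 | 75.0 | 2.6 | 22.3 |

south-east run (percent of the substrate charged)

| time / min | target / % | isomer of the product / % | substrate / % |
|---|---|---|---|
| 8.00 | 43.6 | 1.1 | 55.7 |
| 20.0 | 65.4 | 2.0 | 33.5 |
| 40.0 | 75.4 | 4.6 | 19.5 |
| 60.0 | 79.4 | 7.1 | 14.0 |
| 80.0 | 77.8 | 9.6 | 11.3 |
| 120 | 76.2 | 15.0 | 8.3 |

(readings scatter by 0.5 percentage points)

- the flask with the highest share of target in all that became target or isomer of the product ("all alike" if they lie within 1.5 percentage points) (theta / alpha / gamma / all alike)
- share of target in all that became target or isomer of the product, theta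
- share of target in all that became target or isomer of the product, alpha
- share of target in all that became target or isomer of the product, gamma

- percent here means substrate units held: one target or isomer of the product counts as two

I began with the substrate, since target has to be born before it can age. In the south-east run 14.0% of the substrate stood at 60.0 min. The reciprocal of [substrate] climbed evenly with time, which gave a half-time of 0.122 h for a 2.0 M charge at 45 °C, and the south-west run gave 0.718 h at 25 °C. Target was born early with a straggling tail, so I put its mean birth at two half-times.

Next I needed the loss. Late in the south-east run the isomer of the product rose 7.9 percentage points in 1.00 h while target stood near 77.8%, a clock of 0.102 h⁻¹. Clock times mean age of target I called the ageing number; for theta it was 0.280, and a one-way exponential fall over that number left a share of 75.6%.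

From the south-west end readings the clock at 25 °C was 0.00763 h⁻¹. Going from 45 °C to 60 °C is 0.750 of the step from 25 °C to 45 °C, and I scaled clock and half-time by that. This gave alpha 2.08 and gamma 0.0303, so gamma kept the higher share, at 97.0%.

The weak link was that 25 °C clock, resting on a rise of 1.5 points with scatter 0.5 points at each end. Averaging readings in pairs gave 0.00732 h⁻¹, so alpha stood at 2.14, a share of 11.8%. Yet the last south-east reading had reached just 0.203, so alpha lay beyond anything read.

The forecast gave gamma as highest, with 75.5%, 15% and 96% for theta, alpha and gamma, and said “The coolest flask keeps the highest share”. The flasks gave 76.1%, 30.8% and 96.6%, with gamma highest.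

    2 substrate → target (k = 6.46 M⁻¹ h⁻¹, Ea = 69.0 kJ mol⁻¹)
    substrate ⇌ dormant form (K = 27.0, k = 0.193 h⁻¹, Ea = 109 kJ mol⁻¹, ΔH = −42.0 kJ mol⁻¹)
    target ⇌ isomer of the product (K = 3.04, k = 0.669 h⁻¹, Ea = 107 kJ mol⁻¹, ΔH = 13.0 kJ mol⁻¹)
    (constants at 60 °C)

The gap of 66 points between alpha and gamma shrinks to 0.68 points in the run where temperature no longer acts on the path from target to isomer of the product, the largest single effect on that gap. Theta, at 0.280, stayed near its one-way share, but alpha, at 2.14, did not. The run of alpha with the undoing of isomer of the product into target taken away gives 14.9% against 30.8%, so that undoing is part of what held target up. This is kinetic against thermodynamic control, and in alpha the step relaxed with a half-life of 0.780 h, short against 3.0 h.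

For a flask like alpha kept at 75 °C, the same scaling gave an ageing number of 15.6, whose one-way fall leaves hardly any target. The computed flask keeps 21.2%.

The data are simulated from invented constants; the scatter is artificial.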